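All runs were computed from invented constants; the scatter is artificial.

At 50 min the flasks are read for one thing: how much target has survived its own over-reaction.

| setting | theta | delta | gamma | beta | blue | teal | amber | green | grey |
|---|---|---|---|---|---|---|---|---|---|
| substrate | 0.039 M | 0.095 M | 0.12 M | 0.10 M | 0.050 M | 0.060 M | 0.050 M | 0.15 M | 0.10 M |
| reagent | 2 equiv | 2 equiv | 2 equiv | 1.3 equiv | 2.00 equiv | 3.00 equiv | 1.00 equiv | 0.500 equiv | 2.00 equiv |
| initiator | 0.71 mol% | 0.71 mol% | 0.71 mol% | 0.71 mol% | 0.71 mol% | 0.25 mol% | 2 mol% | 2 mol% | 0.71 mol% |
| remark | run made earlier | run made earlier | run made earlier | run made earlier |  |  |  |  |  |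
| time |  |  |  |  | 50 min | 50 min | 50 min | 50 min | 50 min |

- theta (time / min: target / %, over-reaction product B / %): 4.00: 22.4, 5.1; 12.0: 36.3, 23.5; 25.0: 37.9, 46.3; 40.0: 33.8, 60.5
- delta (time / min: target / %, over-reaction product B / %): 4.00: 23.7, 13.9; 12.0: 31.0, 45.7; 25.0: 28.5, 66.5; 40.0: 22.6, 74.8
- gamma (time / min: target / %, over-reaction product B / %): 3.00: 22.2, 11.3; 6.00: 27.4, 28.5; 15.0: 28.1, 56.9; 40.0: 21.8, 77.0
- beta (time / min: target / %, over-reaction product B / %): 3.00: 24.4, 6.2; 6.00: 36.4, 16.5; 15.0: 51.8, 32.0; 40.0: 57.3, 33.4

(standard deviation of a reading: 0.5 percentage points)

1. all flasks from highest to lowest share of target in all that became target or over-reaction product B, at 50 min (blue / teal / amber / green / grey)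
2. the same order at 6.0 h (blue / teal / amber / green / grey)
3. the share of target in all that became target or over-reaction product B of the flask you put first, at 50 min
4. the share of target in all that became target or over-reaction product B of the flask you put last, at 50 min

- the earlier runs were read with a standard deviation of 0.5 percentage points
- on the list of suspects stand: initiator -> 2 initiating radical; substrate + initiating radical -> capped initiator + first chain carrier; reagent + first chain carrier <-> target + second chain carrier; substrate + second chain carrier -> by-product + first chain carrier; 2 second chain carrier -> ended chains; target -> over-reaction product A; 2 reagent -> homo dimer; reagent + target -> over-reaction product B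
- the share counts what is present at the end, not what went on to other products

1. What is in the flask: substrate turns into target by a chain, and target meets reagent to give over-reaction product B. Each target costs one reagent and each over-reaction product B costs two. Homo dimer is left out of this book.

2. All quantities are fractions of the substrate charge: x consumed, a substrate left, r reagent, p target, b over-reaction product B, e reagent charged. Dividing the rate of b by the rate of x removes time: db/dx = S·r·p/a.

3. S is the selectivity factor, the over-reaction constant times the substrate charge, over the pseudo-first-order constant of substrate loss. Between 3.00 min and 6.00 min in beta, b rose 0.462 per unit of x, while r·p/a averaged 0.385. So S reads 1.20, with the scatter of those readings.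

4. Taking the substrate loss constant to grow with the root of the initiator concentration, S goes as the root of substrate charge over initiator loading, which gives 0.876 for green.

5. Green has reagent as limiting reagent. Taking a as one, p as x, and r falling in a straight line from e, the part lost to over-reaction product B is S times e squared over 6. That is 3.65%, so my reckoning puts green's share at 96.3%; it does not cover flasks with reagent in excess.

6. What will stand in green is target and unused substrate: beta's over-reaction product B rose 1.4 percentage points between 15.0 min and 40.0 min. For the share, green's reagent charge is not to be raised, since in this reckoning the loss goes with its square.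

7. The forecast: green > amber > blue > grey > teal at 50 min, green > amber > blue > grey > teal at 6.0 h, top 96% (91% to 98.5%), low 12% (8% to 17%), with the ground “Beta's plateau shows target survives once reagent is gone”.

    initiator → 2 initiating radical (k = 1.90 × 10⁻⁴ /s)
    substrate + initiating radical → capped initiator + first chain carrier (k = 6.20 × 10⁵ /M/s)
    reagent + first chain carrier ⇌ target + second chain carrier (K = 0.170, k = 10000 /M/s)
    substrate + second chain carrier → by-product + first chain carrier (k = 70000 /M/s)
    2 second chain carrier → ended chains (k = 1.50 × 10⁸ /M/s)
    target → over-reaction product A (k = 1.70 × 10⁻⁶ /s)
    2 reagent → homo dimer (k = 5.70 × 10⁻⁴ /M/s)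
    reagent + target → over-reaction product B (k = 0.0240 /M/s)

The flasks give green > amber > blue > grey > teal at 50 min and green > amber > grey > blue > teal at 6.0 h, with top 95.6% and low 9.38%. Green lost 4.40% against the reckoned 3.65%; its neighbour at 0.120 equiv lost 0.279% against a reckoned 0.210%. Green held reagent at 0% at 50.0 min, and its share goes from 95.6% then to 95.4% at 500 min. At 50 min blue kept 9.9% of its reagent and grey 3.4%, and at 6.0 h their shares stand at 12.2% and 14.4%, their order reversed from that at 50 min. Teal kept 24% of its reagent at 50 min, and its share falls from 9.38% then to 0% at 500 min.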